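| setting | amber | larch | elm | maple | oak |
|---|---|---|---|---|---|
| starting material | 0.070 M | 0.14 M | 0.14 M | 0.14 M | 0.14 M |
| second substrate | 0.070 M | 0.0700 M | 0.0700 M | 0.0700 M | 0.0700 M |
| free catalyst | 7 mM | 7.0 mM | 7.0 mM | 7.0 mM | 7.0 mM |
| impurity | 5.5 mM | 5.5 mM | 5.5 mM | 5.5 mM | 5.5 mM |
| temperature | 80 °C |  | 80 °C | 65 °C | 50 °C |
| remark | run made earlier | at 80 °C until 10 h, from then on at 50 °C |  |  |  |
| time |  | 20 h | 20 h | 20 h | 20 h |

amber run (percent of the starting material charged)

| time / h | target / % | starting material / % |
|---|---|---|
| 0.250 | 9 | 89 |
| 0.833 | 25 | 78 |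
| 1.33 | 29 | 71 |
| 2.00 | 36 | 62 |
| 3.00 | 44 | 53 |
| 4.00 | 55 | 45 |

(readings scatter by 1.5 percentage points)

- the numbers in the tables scatter with a standard deviation of 1.5 percentage points
- steps thought possible: 2 free catalyst <-> resting dimer; catalyst intermediate B -> free catalyst + second product; starting material + free catalyst <-> catalyst intermediate A; free catalyst + impurity -> spent catalyst B; catalyst intermediate A -> free catalyst + target; catalyst intermediate B -> spent catalyst A; second substrate + free catalyst <-> catalyst intermediate B
- the earlier runs do not show what temperature does; that part of a forecast is a guess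

- the flask that comes out highest in amount of target, in percent of the starting material charged, or "all alike" when all lie within 1.5 percentage points (larch / elm / maple / oak / all alike)
- target at the end, in percent of the starting material charged, larch
- target at the end, in percent of the starting material charged, elm
- target at the end, in percent of the starting material charged, maple
- target at the end, in percent of the starting material charged, oak

Time came first: in the amber run target formed at 25.2 mM h⁻¹ on average over the first 0.250 h, but at 6.65 mM h⁻¹ between 2.00 h and 4.00 h, a reading lower by a factor of 3.79. I put this down to the step in which free catalyst and impurity give spent catalyst B. The impurity is the limiting reagent of that pair, at 5.5 mM against 7.0 mM. So I carried one quantity: the catalyst surplus S, the free catalyst charged minus the impurity charged, 1.50 mM. The charges allow a drop in working catalyst by a factor of 4.67.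

Elm is amber's near twin, with the same catalyst, impurity, second substrate and temperature, hence the same S, but twice the starting material. I took the late rate as proportional to S and to the starting material present, as the step of starting material with free catalyst reads: a pseudo-first-order decay. On that assumption the time constant τ is the same in amber and elm, so elm makes target faster in mM per hour than amber but takes the same time for the same percentage. Amber's starting material fell from 62% at 2.00 h to 45% at 4.00 h, which reads as τ = 6.24 h. Elm, with 20 h available, should then reach about 95.9%. Temperature was a guess: I expected slower runs in the cooler flasks, and elm highest, being hotter than maple and oak and hotter than larch's second half.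

The forecast chose elm at 78%, below my figure, with larch 60%, maple 46% and oak 21%, reasoning that “the impurity kills about 5.5 of the 7 mM catalyst”.

The flasks gave elm as the highest: elm 98.4%, larch 84.1%, maple 61.5%, oak 17.9%.

    2 free catalyst ⇌ resting dimer, settled at all times (K = 41.0 M⁻¹, ΔH = −3.00 kJ mol⁻¹)
    catalyst intermediate B → free catalyst + second product (k = 41.1 h⁻¹, Ea = 79.0 kJ mol⁻¹)
    starting material + free catalyst ⇌ catalyst intermediate A (K = 12.0 M⁻¹, k = 125 M⁻¹ h⁻¹, Ea = 68.0 kJ mol⁻¹, ΔH = 9.00 kJ mol⁻¹)
    free catalyst + impurity → spent catalyst B (k = 885 M⁻¹ h⁻¹, Ea = 66.0 kJ mol⁻¹)
    catalyst intermediate A → free catalyst + target (k = 1.58 h⁻¹, Ea = 99.0 kJ mol⁻¹)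
    catalyst intermediate B → spent catalyst A (k = 0.166 h⁻¹, Ea = 111 kJ mol⁻¹)
    second substrate + free catalyst ⇌ catalyst intermediate B (K = 120 M⁻¹, k = 767 M⁻¹ h⁻¹, Ea = 63.0 kJ mol⁻¹, ΔH = 9.00 kJ mol⁻¹)
    (constants at 50 °C)

In larch at 20.0 h, spent catalyst B held 78.6% of the catalyst charged, matching the impurity share 78.6%. The surplus share, 21.4%, stood as spent catalyst A 11.0%, free catalyst 8.17%, catalyst intermediate A 1.88% and resting dimer 0.384%. A neighbour of larch charged with 0.0093 M of impurity has S of −2.30 mM, so 2.30 mM of impurity should outlast the catalyst. Adding the 0.455 mM of catalyst lost as spent catalyst A gives 2.76 mM, and that flask kept 2.76 mM of impurity, with free catalyst at 0% and target at 6.16%.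

The earlier runs and the new flask were generated by integration with made-up constants, noise included.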